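**Retrosynthetic overview**
1. Target 19 comes from desilylation and hydrogenation/hydrogenolysis of E-enone 17, which is made by cross-metathesis of phthalide alkene 10 with vinyl ketone 16 (C8'–C9' bond of the side chain).
2. Vinyl ketone 16 comes from Weinreb amide 15, from (S)-γ-valerolactone 13, from ethyl levulinate 11 by ketoreductase reduction (carbinol stereocentre).
3. Phthalide 10 comes from bis-benzyl phthalide 8 by chelation-controlled 7-O-debenzylation and O-methylation, which differentiates the two phenols.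
4. Phthalide 8 comes from (S)-bromo alcohol 7 by Pd-catalysed carbonylative lactonisation; 7 from ketone 6 by CBS reduction (first stereocentre); 6 from bromo aldehyde 2 and Grignard reagent 4; 2 from aldehyde 1.
5. Rings: the benzene ring is bought; the only ring formed is the γ-lactone of the phthalide, closed in step 5.

Assumption: a commercial (S)-selective ketoreductase with isopropanol-coupled NADPH recycling is available, and the target is the open-chain γ-hydroxy ketone as drawn, (S) at the lactone carbon and (S) at the carbinol carbon.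

**Route**

Step 1
Reactants: 1 3,5-bis(benzyloxy)benzaldehyde
Product: 2 3,5-bis(benzyloxy)-2-bromobenzaldehyde
Conditions: NBS (1.05 equiv), MeCN, 0 °C → rt
Reagents that add atoms: N-bromosuccinimide, O=C1CCC(=O)N1Br
Why: Electrophilic aromatic bromination goes to the position ortho to one benzyloxy group and para to the other (C2 = C6 by symmetry), which is less hindered than C4, so a single monobromide forms.

Step 2
Reactants: 2 3,5-bis(benzyloxy)-2-bromobenzaldehyde; 3 9-bromonon-1-ene
Product: 5 rac-1-[3,5-bis(benzyloxy)-2-bromophenyl]dec-9-en-1-ol, via non-8-en-1-ylmagnesium bromide 4 (not isolated)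
Conditions: 3, Mg turnings, THF, rt; then 2, THF, −78 → 0 °C; cold 1 M HCl quench
Reagents that add atoms: none
Why: Grignard addition of a primary alkylmagnesium bromide to the aldehyde is faster than any exchange at the aryl bromide at low temperature; the carbinol forms racemic and is erased in step 3.

Step 3
Reactants: 5 rac-1-[3,5-bis(benzyloxy)-2-bromophenyl]dec-9-en-1-ol
Product: 6 1-[3,5-bis(benzyloxy)-2-bromophenyl]dec-9-en-1-one
Conditions: Dess–Martin periodinane (1.3 equiv), CH2Cl2, rt
Reagents that add atoms: none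
Why: Dess–Martin oxidation converts the secondary benzylic alcohol to the aryl ketone under neutral conditions that leave the alkene, aryl bromide and benzyl ethers untouched.

Step 4
Reactants: 6 1-[3,5-bis(benzyloxy)-2-bromophenyl]dec-9-en-1-one
Product: 7 (S)-1-[3,5-bis(benzyloxy)-2-bromophenyl]dec-9-en-1-ol
Conditions: (R)-Me-CBS oxazaborolidine [(R)-1-methyl-3,3-diphenyltetrahydro-1H,3H-pyrrolo[1,2-c][1,3,2]oxazaborole] (20 mol%), catecholborane (1.8 equiv), toluene, −78 → −40 °C; then H2O
Reagents that add atoms: none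
Why: In this Corey–Bakshi–Shibata reduction the (R)-catalyst binds the ketone with the large bromoaryl group away from its B-methyl and delivers hydride to give the (S)-carbinol (same sense as (R)-CBS giving (S)-1-phenylethanol), and catecholborane at low temperature does not hydroborate the terminal alkene.

Step 5
Reactants: 7 (S)-1-[3,5-bis(benzyloxy)-2-bromophenyl]dec-9-en-1-ol
Product: 8 (S)-5,7-bis(benzyloxy)-3-(non-8-en-1-yl)isobenzofuran-1(3H)-one
Conditions: Pd(OAc)2 (5 mol%), Xantphos (6 mol%), CO (1 atm), Et3N, toluene, 90 °C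
Reagents that add atoms: carbon monoxide, [C-]#[O+]
Why: Palladium-catalysed carbonylative lactonisation (oxidative addition of the aryl bromide to zerovalent palladium, CO insertion, intramolecular alcoholysis of the acylpalladium) closes the five-membered lactone without breaking the C–O bond of the stereocentre, so (S) is retained.

Step 6
Reactants: 8 (S)-5,7-bis(benzyloxy)-3-(non-8-en-1-yl)isobenzofuran-1(3H)-one
Product: 9 (S)-5-(benzyloxy)-7-hydroxy-3-(non-8-en-1-yl)isobenzofuran-1(3H)-one
Conditions: BCl3 (1.1 equiv), CH2Cl2, −78 °C; then H2O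
Reagents that add atoms: none
Why: Chelation-controlled Lewis-acid ether cleavage: BCl3 bridges the lactone carbonyl and the neighbouring 7-oxygen and removes only that benzyl group at −78 °C, while the 5-benzyl ether has no such assistance.

Step 7
Reactants: 9 (S)-5-(benzyloxy)-7-hydroxy-3-(non-8-en-1-yl)isobenzofuran-1(3H)-one
Product: 10 (S)-5-(benzyloxy)-7-methoxy-3-(non-8-en-1-yl)isobenzofuran-1(3H)-one
Conditions: MeI, K2CO3, DMF, rt
Reagents that add atoms: iodomethane, CI
Why: Williamson O-methylation of the only free phenol; K2CO3 is too weak to deprotonate the C3–H of the lactone, so the stereocentre is safe.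

Step 8
Reactants: 11 ethyl levulinate (ethyl 4-oxopentanoate)
Product: 13 (S)-γ-valerolactone [(S)-5-methyldihydrofuran-2(3H)-one], via ethyl (S)-4-hydroxypentanoate 12 (not isolated)
Conditions: (S)-selective ketoreductase (NADPH-dependent alcohol dehydrogenase, Prelog type), NADP+ (cat.), i-PrOH, KH2PO4/K2HPO4 buffer pH 7, 30 °C; then extraction, TsOH (cat.), CH2Cl2, rt
Reagents that add atoms: none
Why: The ketoreductase delivers hydride from NADPH to the re face of the methyl ketone (Prelog selectivity) to set the (S)-carbinol in very high ee, with isopropanol recycling the cofactor, and acid-catalysed lactonisation then gives the stable lactone.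

Step 9
Reactants: 13 (S)-γ-valerolactone
Product: 14 (S)-4-hydroxy-N-methoxy-N-methylpentanamide
Conditions: MeNH(OMe)·HCl (2 equiv), i-PrMgCl (4 equiv), THF, −20 → 0 °C; cold 1 M HCl quench; used crude at once
Reagents that add atoms: N,O-dimethylhydroxylamine hydrochloride, CNOC.Cl
Why: Weinreb amide formation by aminolysis of the lactone with the chloromagnesium amide; the stereocentre is not involved.

Step 10
Reactants: 14 (S)-4-hydroxy-N-methoxy-N-methylpentanamide
Product: 15 (S)-4-[(tert-butyldimethylsilyl)oxy]-N-methoxy-N-methylpentanamide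
Conditions: TBSCl, imidazole, DMF, rt
Reagents that add atoms: tert-butyldimethylsilyl chloride, CC(C)(C)[Si](C)(C)Cl
Why: Silylation of the secondary alcohol blocks re-lactonisation and protects the carbinol for the Grignard and metathesis steps.

Step 11
Reactants: 15 (S)-4-[(tert-butyldimethylsilyl)oxy]-N-methoxy-N-methylpentanamide
Product: 16 (S)-6-[(tert-butyldimethylsilyl)oxy]hept-1-en-3-one
Conditions: CH2=CHMgBr (1.5 equiv), THF, 0 °C; inverse quench into cold 1 M HCl; used promptly
Reagents that add atoms: vinylmagnesium bromide, C=C[Mg]Br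
Why: Weinreb ketone synthesis, in which the chelated tetrahedral intermediate prevents over-addition and the acidic inverse quench keeps the freed amine from adding to the enone.

Step 12
Reactants: 10 (S)-5-(benzyloxy)-7-methoxy-3-(non-8-en-1-yl)isobenzofuran-1(3H)-one; 16 (S)-6-[(tert-butyldimethylsilyl)oxy]hept-1-en-3-one
Product: 17 (S)-5-(benzyloxy)-3-[(S,E)-13-[(tert-butyldimethylsilyl)oxy]-10-oxotetradec-8-en-1-yl]-7-methoxyisobenzofuran-1(3H)-one
Conditions: second-generation Hoveyda–Grubbs catalyst, RuCl2(SIMes)(=CH-C6H4-2-O-i-Pr) (5 mol%), 16 (3 equiv), CH2Cl2, 40 °C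
Reagents that add atoms: none
Why: Olefin cross-metathesis between a readily reacting terminal alkene and an electron-poor vinyl ketone that does not homodimerise gives the E-enone selectively with loss of ethylene.

Step 13
Reactants: 17 (S)-5-(benzyloxy)-3-[(S,E)-13-[(tert-butyldimethylsilyl)oxy]-10-oxotetradec-8-en-1-yl]-7-methoxyisobenzofuran-1(3H)-one
Product: 18 (S)-3-[(S)-13-[(tert-butyldimethylsilyl)oxy]-10-oxotetradecyl]-5-hydroxy-7-methoxyisobenzofuran-1(3H)-one
Conditions: H2 (1 atm), 10% Pd/C, EtOAc, rt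
Reagents that add atoms: none
Why: Heterogeneous catalytic hydrogenation saturates the enone C=C and hydrogenolyses the aryl benzyl ether in one operation, while the aliphatic ketone, silyl ether and lactone are inert at 1 atm in EtOAc.

Step 14
Reactants: 18 (S)-3-[(S)-13-[(tert-butyldimethylsilyl)oxy]-10-oxotetradecyl]-5-hydroxy-7-methoxyisobenzofuran-1(3H)-one
Product: 19 (S)-5-hydroxy-3-[(S)-13-hydroxy-10-oxotetradecyl]-7-methoxyisobenzofuran-1(3H)-one
Conditions: HF·pyridine, pyridine/THF, 0 °C → rt
Reagents that add atoms: none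
Why: Fluoride-driven desilylation (strong Si–F bond) under buffered, non-basic conditions frees the secondary alcohol without touching the lactone, phenol or ketone and without affecting either stereocentre.

**Compound list**
1 | 3,5-bis(benzyloxy)benzaldehyde | O=Cc1cc(OCc2ccccc2)cc(OCc2ccccc2)c1 | starting material
2 | 3,5-bis(benzyloxy)-2-bromobenzaldehyde | O=Cc1cc(OCc2ccccc2)cc(OCc2ccccc2)c1Br | intermediate
3 | 9-bromonon-1-ene | BrCCCCCCCC=C | starting material
4 | non-8-en-1-ylmagnesium bromide | C=CCCCCCCC[Mg]Br | intermediate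
5 | rac-1-[3,5-bis(benzyloxy)-2-bromophenyl]dec-9-en-1-ol | OC(CCCCCCCC=C)c1cc(OCc2ccccc2)cc(OCc2ccccc2)c1Br | intermediate
6 | 1-[3,5-bis(benzyloxy)-2-bromophenyl]dec-9-en-1-one | C=CCCCCCCCC(=O)c1cc(OCc2ccccc2)cc(OCc2ccccc2)c1Br | intermediate
7 | (S)-1-[3,5-bis(benzyloxy)-2-bromophenyl]dec-9-en-1-ol | O[C@H](c1cc(OCc2ccccc2)cc(OCc2ccccc2)c1Br)CCCCCCCC=C | intermediate
8 | (S)-5,7-bis(benzyloxy)-3-(non-8-en-1-yl)isobenzofuran-1(3H)-one | c3ccccc3COc1cc(OCc4ccccc4)cc2c1C(=O)O[C@H]2CCCCCCCC=C | intermediate
9 | (S)-5-(benzyloxy)-7-hydroxy-3-(non-8-en-1-yl)isobenzofuran-1(3H)-one | Oc1cc(OCc3ccccc3)cc2c1C(=O)O[C@H]2CCCCCCCC=C | intermediate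
10 | (S)-5-(benzyloxy)-7-methoxy-3-(non-8-en-1-yl)isobenzofuran-1(3H)-one | COc1cc(OCc3ccccc3)cc2c1C(=O)O[C@H]2CCCCCCCC=C | intermediate
11 | ethyl levulinate (ethyl 4-oxopentanoate) | CCOC(=O)CCC(C)=O | starting material
12 | ethyl (S)-4-hydroxypentanoate | CCOC(=O)CC[C@H](C)O | intermediate
13 | (S)-γ-valerolactone [(S)-5-methyldihydrofuran-2(3H)-one] | O=C1CC[C@H](C)O1 | intermediate
14 | (S)-4-hydroxy-N-methoxy-N-methylpentanamide | CON(C)C(=O)CC[C@H](C)O | intermediate
15 | (S)-4-[(tert-butyldimethylsilyl)oxy]-N-methoxy-N-methylpentanamide | CON(C)C(=O)CC[C@H](C)O[Si](C)(C)C(C)(C)C | intermediate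
16 | (S)-6-[(tert-butyldimethylsilyl)oxy]hept-1-en-3-one | C=CC(=O)CC[C@H](C)O[Si](C)(C)C(C)(C)C | intermediate
17 | (S)-5-(benzyloxy)-3-[(S,E)-13-[(tert-butyldimethylsilyl)oxy]-10-oxotetradec-8-en-1-yl]-7-methoxyisobenzofuran-1(3H)-one | COc1cc(OCc3ccccc3)cc2c1C(=O)O[C@H]2CCCCCCC/C=C/C(=O)CC[C@H](C)O[Si](C)(C)C(C)(C)C | intermediate
18 | (S)-3-[(S)-13-[(tert-butyldimethylsilyl)oxy]-10-oxotetradecyl]-5-hydroxy-7-methoxyisobenzofuran-1(3H)-one | COc1cc(O)cc2c1C(=O)O[C@H]2CCCCCCCCCC(=O)CC[C@H](C)O[Si](C)(C)C(C)(C)C | intermediate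
19 | (S)-5-hydroxy-3-[(S)-13-hydroxy-10-oxotetradecyl]-7-methoxyisobenzofuran-1(3H)-one | COc1cc(O)cc2c1C(=O)O[C@H]2CCCCCCCCCC(=O)CC[C@H](C)O | target

**Totals**
Total step count: 14. Longest linear sequence: 10 steps (steps 1–7, then 12–14, from compound 1). The side-chain fragment takes 4 steps (8–11).

**Steps most likely to fail, with fallbacks**

Step 4 (enantioselectivity or conversion of the CBS reduction on a hindered ortho-bromo aryl ketone). The fallback sets out from 6 and returns at 8, bypassing 7. The aryl bromide of 6 is carbonylated in methanol (Pd(OAc)2, Xantphos, CO, Et3N, MeOH/toluene, 80 °C) to give methyl 2,4-bis(benzyloxy)-6-(dec-9-enoyl)benzoate F1. This keto ester is reduced by asymmetric transfer hydrogenation with RuCl(p-cymene)[(S,S)-TsDPEN] in HCO2H/Et3N to methyl (S)-2,4-bis(benzyloxy)-6-(1-hydroxydec-9-en-1-yl)benzoate F2, which lactonises in the same pot with loss of methanol to phthalide 8.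

Step 5 (carbonylation of an electron-rich aryl bromide flanked on both sides). The fallback sets out from 7 and returns at 8. Compound 7 is treated with n-BuLi (2.2 equiv, THF, −78 °C), which deprotonates the alcohol and then exchanges bromine for lithium to give the dilithio species lithium (S)-1-[3,5-bis(benzyloxy)-2-lithiophenyl]dec-9-en-1-olate F3. Quenching with CO2 and acidifying gives (S)-2,4-bis(benzyloxy)-6-(1-hydroxydec-9-en-1-yl)benzoic acid F4, which closes to 8 with catalytic TsOH in toluene at rt.

Step 6 (selectivity of the mono-debenzylation). The fallback sets out from 8 and returns at 9. Both benzyl ethers are removed with excess BCl3 and pentamethylbenzene as cation scavenger (CH2Cl2, −78 °C) to give (S)-5,7-dihydroxy-3-(non-8-en-1-yl)isobenzofuran-1(3H)-one F5. F5 is then re-benzylated with BnBr (1.05 equiv) and K2CO3 in acetone at rt, which goes to the more acidic 5-OH that is not hydrogen-bonded to the lactone carbonyl and gives 9.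

**Further compounds**
F1 | step 4 | methyl 2,4-bis(benzyloxy)-6-(dec-9-enoyl)benzoate | COC(=O)c1c(OCc2ccccc2)cc(OCc2ccccc2)cc1C(=O)CCCCCCCC=C
F2 | step 4 | methyl (S)-2,4-bis(benzyloxy)-6-(1-hydroxydec-9-en-1-yl)benzoate | O[C@H](c1cc(OCc2ccccc2)cc(OCc2ccccc2)c1C(=O)OC)CCCCCCCC=C
F3 | step 5 | lithium (S)-1-[3,5-bis(benzyloxy)-2-lithiophenyl]dec-9-en-1-olate | [Li]O[C@H](c1cc(OCc2ccccc2)cc(OCc2ccccc2)c1[Li])CCCCCCCC=C
F4 | step 5 | (S)-2,4-bis(benzyloxy)-6-(1-hydroxydec-9-en-1-yl)benzoic acid | O[C@H](c1cc(OCc2ccccc2)cc(OCc2ccccc2)c1C(=O)O)CCCCCCCC=C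
F5 | step 6 | (S)-5,7-dihydroxy-3-(non-8-en-1-yl)isobenzofuran-1(3H)-one | Oc1cc(O)cc2c1C(=O)O[C@H]2CCCCCCCC=C
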